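How high does the complex with two exchanged stand in this flask, and when? Incoming ligand enters from the held gas, decomposes, and replaces the leaving ligand on the complex stepwise.

| flask | starting complex | gas | remark | time |
|---|---|---|---|---|
| ochre | 0.28 mM | 0.0081 mM (held) | run made earlier |  |
| violet | 0.44 mM | 0.0081 mM (held) | run made earlier |  |
| flask | 0.20 mM | 0.0081 mM (held) |  | 12 min |

| ochre: time / min | ochre: complex with two exchanged / % | violet: time / min | violet: complex with two exchanged / % |
|---|---|---|---|
| 0.167 | 2.7 | 0.167 | 2.6 |
| 0.333 | 7.1 | 0.333 | 5.5 |
| 0.833 | 8.4 | 0.833 | 8.1 |
| 2.00 | 4.0 | 2.00 | 5.2 |
| 4.00 | 1.8 | 4.00 | 2.4 |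
| 10.0 | 0.2 | 10.0 | 0 |

(scatter of a reading: 0.5 percentage points)

1. time up to 12 min at which complex with two exchanged stands highest
2. the amount of complex with two exchanged, in percent of the starting complex charged, at that time

- at the start none of incoming ligand is dissolved
- candidate steps: complex with three exchanged + incoming ligand -> leaving ligand + complex with four exchanged; complex with one exchanged + incoming ligand -> leaving ligand + complex with two exchanged; gas <-> incoming ligand; complex with two exchanged + incoming ligand -> leaving ligand + complex with three exchanged; incoming ligand -> decomposed reagent; starting complex + incoming ligand -> leaving ligand + complex with one exchanged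

Set the two runs side by side. At 0.833 min ochre reads 8.4 % and violet 8.1 %, a gap of 0.3 percentage points, which is smaller than the scatter of 0.5 points, although violet holds 1.57 times the charge of ochre. The rows beside it do differ: at 0.333 min ochre is ahead, 7.1 % against 5.5 %, and at 2.00 min it has fallen further, 4.0 % against 5.2 %. So between these runs the charge moves the time more visibly than the height.

The step making this intermediate of consecutive reactions and the step using it both take incoming ligand as partner, so the ligand level multiplies both and drops out of their ratio. The mean of the two top readings, 8.25 %, is my reading of the peak share, the highest percent of the charge standing as complex with two exchanged. For this flask, with 0.20 mM of starting complex, I commit to that height, reached between 0.333 min and 0.833 min.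

The forecast gives 8.9 % (7.9 % to 10.2 %) at 0.55 min (0.38 min to 0.8 min), on the ground that “The held gas gives nearly the same percent curves”.

    complex with three exchanged + incoming ligand → leaving ligand + complex with four exchanged (k = 8700 M⁻¹ s⁻¹)
    complex with one exchanged + incoming ligand → leaving ligand + complex with two exchanged (k = 1400 M⁻¹ s⁻¹)
    gas ⇌ incoming ligand, rate k3*(csat - [incoming ligand]) (kL = 9.70 s⁻¹)
    complex with two exchanged + incoming ligand → leaving ligand + complex with three exchanged (k = 12000 M⁻¹ s⁻¹)
    incoming ligand → decomposed reagent (k = 0.190 s⁻¹)
    starting complex + incoming ligand → leaving ligand + complex with one exchanged (k = 25000 M⁻¹ s⁻¹)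

This flask peaks at 0.602 min with 8.62 %, inside both forecast ranges and 0.28 points below the forecast's height. With the starting complex of this flask doubled, the highest amount is 8.62 %. On the 0.20 mM of this flask, the peak share read from the two runs gives 0.0165 mM of complex with two exchanged. For the neighbouring flask with 0.12 mM of starting complex, the peak share gives 0.00990 mM of complex with two exchanged, and that flask reaches 8.62 %, which is 0.0103 mM.

Readings and results come from a simulation for an exercise; noise was put on by code.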